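**Plan**

1. Retrosynthetic cuts, in order: the butenolide C3–vinyl bond (Stille); the lactone ring, i.e. its C–O bond and the bond from lactone C4 to C5 (terminal alkyne plus (E)-2,3-dibromopropenoic acid); the central CH=CH of the polyene (Horner–Wadsworth–Emmons); the ring A–alkyne bond (Sonogashira); in ring B the C1–C6 bond and, before it, the bonds from C6 to C7 and from C3 to C2.
2. Enabling feature: in ring B the gem-dimethyl carbon C1 is bonded to the fully substituted carbinol C6, which lies next to the methyl carbinol C5. C1 can therefore be born as a tertiary radical from an isobutenyl group and C6 as a ketone carbon, while C6, C5 (with its methyl and oxygen), C4 and C3 are the chain of (S)-citramalic acid.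
3. Forward: the acyclic chain is assembled and ring B closes first (radical 6-exo closure); its one-carbon arm is extended to an E-vinylstannane. Separately ring A (from actinol) is joined to the polyenyne chain; the butenolide ring closes second to last; ring B is attached last.
4. Stereocentres: C5 from (S)-citramalic acid, C3 by Corey–Bakshi–Shibata reduction, C6 in the ring closure under control of C5 and C3, ring A C3 from (4R,6R)-actinol.
5. Alkene geometry: from (E)-3-methylpent-2-en-4-yn-1-ol, E-selective Wittig and Horner–Wadsworth–Emmons steps, anti lactonisation (Z) and syn hydrostannation (E).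

Key step: step 9

Assumption: the SMILES is read as ring B (3R,5S,6S), with the 5,6-diol trans and the C3 hydroxyl cis to the C6 hydroxyl, and ring A (3R). Ring atoms are labelled C1 (gem-dimethyl carbon) to C6 (carbon bearing the side chain), and C7 and C8 are the two vinyl carbons between ring B and the lactone.

**Route**

Step 1
Reactants: 1 (S)-citramalic acid
Product: 2 2-[(4S)-2,2,4-trimethyl-5-oxo-1,3-dioxolan-4-yl]acetic acid
Conditions: Me2C(OMe)2, TsOH·H2O (cat.), CH2Cl2, rt
Reagents that add atoms: 2,2-dimethoxypropane COC(C)(C)OC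
Why: acid-catalysed transketalisation should lock the tertiary hydroxyl and the adjacent carboxyl into the five-membered dioxolanone and leave the CH2CO2H arm free, with no bond to the stereocentre touched.

Step 2
Reactants: 2 2-[(4S)-2,2,4-trimethyl-5-oxo-1,3-dioxolan-4-yl]acetic acid; 3 (2-methylprop-1-en-1-yl)magnesium bromide
Product: 5 (5S)-2,2,5-trimethyl-5-(4-methyl-2-oxopent-3-en-1-yl)-1,3-dioxolan-4-one, via acid chloride 4 (not isolated)
Conditions: (COCl)2, DMF (cat.), CH2Cl2, 0 °C to rt, evaporate; then 3, CuI (10 mol %), THF, −78 °C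
Reagents that add atoms: none
Why: acid chloride formation followed by copper-catalysed acylation of the alkenyl Grignard reagent should give the isobutenyl ketone, since the acid chloride reacts far faster than the hindered dioxolanone carbonyl and the β,β-disubstituted enone does not take up a second equivalent at −78 °C.

Step 3
Reactants: 5 (5S)-2,2,5-trimethyl-5-(4-methyl-2-oxopent-3-en-1-yl)-1,3-dioxolan-4-one
Product: 6 (5S)-5-[(2S)-2-hydroxy-4-methylpent-3-en-1-yl]-2,2,5-trimethyl-1,3-dioxolan-4-one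
Conditions: (R)-Me-CBS oxazaborolidine [(R)-1-methyl-3,3-diphenyltetrahydro-1H,3H-pyrrolo[1,2-c][1,3,2]oxazaborole] (20 mol %), catecholborane, toluene, −78 °C; MeOH quench, pH 7 work-up
Reagents that add atoms: none
Why: Corey–Bakshi–Shibata reduction, in which the alkenyl group should act as the large substituent so that the (R)-catalyst gives the (S)-allylic alcohol (future C3) by 1,2-reduction under reagent control.

Step 4
Reactants: 6 (5S)-5-[(2S)-2-hydroxy-4-methylpent-3-en-1-yl]-2,2,5-trimethyl-1,3-dioxolan-4-one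
Product: 7 (5S)-5-[(2S)-2-(tert-butyldimethylsilyloxy)-4-methylpent-3-en-1-yl]-2,2,5-trimethyl-1,3-dioxolan-4-one
Conditions: TBSCl, imidazole, DMF, rt
Reagents that add atoms: tert-butyldimethylsilyl chloride CC(C)(C)[Si](C)(C)Cl
Why: standard silylation of a secondary alcohol, which also removes the hydroxyl that could otherwise lactonise onto the dioxolanone.

Step 5
Reactants: 7 (5S)-5-[(2S)-2-(tert-butyldimethylsilyloxy)-4-methylpent-3-en-1-yl]-2,2,5-trimethyl-1,3-dioxolan-4-one
Product: 8 (2S,4S)-4-(tert-butyldimethylsilyloxy)-2-hydroxy-N-methoxy-N,2,6-trimethylhept-5-enamide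
Conditions: AlMe3, MeNH(OMe)·HCl, CH2Cl2, 0 °C to rt
Reagents that add atoms: N,O-dimethylhydroxylamine hydrochloride CNOC.Cl
Why: Weinreb aminolysis of the activated dioxolanone by the aluminium amide should open the ring with loss of acetone and retain C5, because no bond to C5 breaks.

Step 6
Reactants: 8 (2S,4S)-4-(tert-butyldimethylsilyloxy)-2-hydroxy-N-methoxy-N,2,6-trimethylhept-5-enamide
Product: 9 (2S,4S)-4-(tert-butyldimethylsilyloxy)-N-methoxy-N,2,6-trimethyl-2-(triethylsilyloxy)hept-5-enamide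
Conditions: TESOTf, 2,6-lutidine, CH2Cl2, −40 to 0 °C
Reagents that add atoms: triethylsilyl trifluoromethanesulfonate CC[Si](CC)(CC)OS(=O)(=O)C(F)(F)F
Why: silyl triflate silylation of a tertiary alcohol, which masks the C5 oxygen so that it can neither chelate nor hydrogen-bond to the ketone in the ring closure.

Step 7
Reactants: 9 (2S,4S)-4-(tert-butyldimethylsilyloxy)-N-methoxy-N,2,6-trimethyl-2-(triethylsilyloxy)hept-5-enamide; 10 chloroiodomethane
Product: 11 (3S,5S)-5-(tert-butyldimethylsilyloxy)-1-chloro-3,7-dimethyl-3-(triethylsilyloxy)oct-6-en-2-one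
Conditions: 10, MeLi·LiBr, THF, −78 °C; aq NH4Cl
Reagents that add atoms: none
Why: Weinreb ketone synthesis with chloromethyllithium made in situ by iodine–lithium exchange, in which the chelated tetrahedral adduct collapses only on quench and so should deliver the chloromethyl ketone (C7 installed) without over-addition.

Step 8
Reactants: 11 (3S,5S)-5-(tert-butyldimethylsilyloxy)-1-chloro-3,7-dimethyl-3-(triethylsilyloxy)oct-6-en-2-one
Product: 12 (3S,5S)-5-(tert-butyldimethylsilyloxy)-3,7-dimethyl-2-oxo-3-(triethylsilyloxy)oct-6-en-1-yl benzoate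
Conditions: PhCO2Na, Bu4NI (cat.), DMF, rt
Reagents that add atoms: sodium benzoate [Na+].[O-]C(=O)c1ccccc1
Why: SN2 displacement of an α-chloro ketone by a carboxylate, which is fast at the activated carbon and free of Favorskii chemistry because the other α-carbon carries no hydrogen.

Step 9
Reactants: 12 (3S,5S)-5-(tert-butyldimethylsilyloxy)-3,7-dimethyl-2-oxo-3-(triethylsilyloxy)oct-6-en-1-yl benzoate
Product: 13 [(1R,2S,4R)-4-(tert-butyldimethylsilyloxy)-1-hydroxy-2,6,6-trimethyl-2-(triethylsilyloxy)cyclohexyl]methyl benzoate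
Conditions: Fe(acac)3 (50 mol %), PhSiH3 (3 equiv), degassed EtOH (0.02 M), 60 °C
Reagents that add atoms: none
Why: (acac)2Fe–H, a trivalent iron hydride formed from Fe(acac)3 and PhSiH3 in ethanol, should pass a hydrogen atom to the alkene CH (future C2) and leave the tertiary radical at C1, which adds to the electron-poor ketone carbon C6; the alkoxyl radical is then reduced by divalent iron or quenched by the solvent to the tertiary alcohol. The closest known reaction type is the iron-mediated hydrogen-atom-transfer (Mukaiyama-type) reductive cyclisation of alkene-tethered ketones to tertiary cycloalkanols. Ring B closes in the 6-exo-trig mode through a chair. The new stereocentre C6 is controlled by C5 and C3: the C3 silyloxy group and the C5 methyl sit equatorial, which puts the C5–OSiEt3 bond axial, and the carbonyl oxygen turns anti to that bond (dipole minimisation, Cornforth-type), so the C6 oxygen ends axial and trans to the C5 oxygen with the benzoyloxymethyl arm equatorial. The step needs Markovnikov hydrogen delivery, which the trisubstituted alkene secures, and capture of the alkoxyl radical faster than its β-scission. The second requirement is served by the silylated C5 oxygen, by a benzoate in place of a benzyl ether (no benzylic C–H within reach of the alkoxyl oxygen and a poorer radical leaving group) and by ethanol as hydrogen donor in large excess.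

Step 10
Reactants: 13 [(1R,2S,4R)-4-(tert-butyldimethylsilyloxy)-1-hydroxy-2,6,6-trimethyl-2-(triethylsilyloxy)cyclohexyl]methyl benzoate
Product: 14 (1R,2S,4R)-4-(tert-butyldimethylsilyloxy)-1-(hydroxymethyl)-2,6,6-trimethyl-2-(triethylsilyloxy)cyclohexan-1-ol
Conditions: iBu2AlH, CH2Cl2, −78 °C; aq potassium sodium tartrate
Reagents that add atoms: none
Why: reductive cleavage of the benzoate ester at low temperature, chosen over basic methanolysis so that no alkoxide-driven silyl migration can occur.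

Step 11
Reactants: 14 (1R,2S,4R)-4-(tert-butyldimethylsilyloxy)-1-(hydroxymethyl)-2,6,6-trimethyl-2-(triethylsilyloxy)cyclohexan-1-ol
Product: 15 (1S,2S,4R)-4-(tert-butyldimethylsilyloxy)-1-hydroxy-2,6,6-trimethyl-2-(triethylsilyloxy)cyclohexane-1-carbaldehyde
Conditions: SO3·pyridine, DMSO, Et3N, CH2Cl2, 0 °C
Reagents that add atoms: none
Why: Parikh–Doering oxidation, in which only the primary alcohol can be oxidised and the vicinal diol is not cleaved as it might be by hypervalent iodine oxidants.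

Step 12
Reactants: 15 (1S,2S,4R)-4-(tert-butyldimethylsilyloxy)-1-hydroxy-2,6,6-trimethyl-2-(triethylsilyloxy)cyclohexane-1-carbaldehyde; 16 dimethyl (1-diazo-2-oxopropyl)phosphonate
Product: 17 (1R,2S,4R)-4-(tert-butyldimethylsilyloxy)-1-ethynyl-2,6,6-trimethyl-2-(triethylsilyloxy)cyclohexan-1-ol
Conditions: 16, K2CO3, MeOH, 0 °C to rt
Reagents that add atoms: none
Why: Seyferth–Gilbert homologation with the Ohira–Bestmann reagent should convert the aldehyde into the terminal alkyne (C8 installed) under mild base that leaves C6, which has no α-hydrogen, unchanged.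

Step 13
Reactants: 17 (1R,2S,4R)-4-(tert-butyldimethylsilyloxy)-1-ethynyl-2,6,6-trimethyl-2-(triethylsilyloxy)cyclohexan-1-ol
Product: 18 (1R,2S,4R)-1-ethynyl-2,6,6-trimethylcyclohexane-1,2,4-triol
Conditions: Bu4NF, THF, rt to 40 °C
Reagents that add atoms: none
Why: fluoride-mediated cleavage of both silyl ethers, done here so that no fluoride ever meets the butenolide.

Step 14
Reactants: 18 (1R,2S,4R)-1-ethynyl-2,6,6-trimethylcyclohexane-1,2,4-triol
Product: 19 (1S,2S,4R)-2,6,6-trimethyl-1-[(E)-2-(tributylstannyl)ethenyl]cyclohexane-1,2,4-triol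
Conditions: Bu3SnH, PdCl2(PPh3)2 (3 mol %), THF, 0 °C to rt
Reagents that add atoms: tributyltin hydride CCCC[SnH](CCCC)CCCC
Why: palladium-catalysed syn hydrostannation of a terminal alkyne, in which the carbinol flanked by two quaternary carbons should direct tin to the terminal carbon and so give the E-vinylstannane.

Step 15
Reactants: 20 (4R,6R)-4-hydroxy-2,2,6-trimethylcyclohexan-1-one
Product: 21 (4R,6R)-4-(tert-butyldimethylsilyloxy)-2,2,6-trimethylcyclohexan-1-one
Conditions: TBSCl, imidazole, DMF, rt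
Reagents that add atoms: tert-butyldimethylsilyl chloride CC(C)(C)[Si](C)(C)Cl
Why: standard silylation of the secondary alcohol ahead of enolate chemistry.

Step 16
Reactants: 21 (4R,6R)-4-(tert-butyldimethylsilyloxy)-2,2,6-trimethylcyclohexan-1-one
Product: 22 (4R)-4-(tert-butyldimethylsilyloxy)-2,6,6-trimethylcyclohex-1-en-1-yl trifluoromethanesulfonate
Conditions: LiN(iPr)2, THF, −78 °C; PhNTf2, −78 °C to rt
Reagents that add atoms: N-phenylbis(trifluoromethanesulfonimide) O=S(=O)(N(c1ccccc1)S(=O)(=O)C(F)(F)F)C(F)(F)F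
Why: enolate O-triflation, regiochemically unambiguous because the ketone can enolise only toward the methyl-bearing carbon.

Step 17
Reactants: 22 (4R)-4-(tert-butyldimethylsilyloxy)-2,6,6-trimethylcyclohex-1-en-1-yl trifluoromethanesulfonate; 23 (2E)-3-methylpent-2-en-4-yn-1-ol
Product: 24 (2E)-5-[(4R)-4-(tert-butyldimethylsilyloxy)-2,6,6-trimethylcyclohex-1-en-1-yl]-3-methylpent-2-en-4-yn-1-ol
Conditions: Pd(PPh3)4 (5 mol %), CuI (10 mol %), Et3N, DMF, rt
Reagents that add atoms: none
Why: Sonogashira coupling of an enol triflate with a terminal alkyne, which should keep the E-geometry of the enynol and tolerate the free primary alcohol.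

Step 18
Reactants: 24 (2E)-5-[(4R)-4-(tert-butyldimethylsilyloxy)-2,6,6-trimethylcyclohex-1-en-1-yl]-3-methylpent-2-en-4-yn-1-ol
Product: 25 [(1R)-4-[(3E)-5-bromo-3-methylpent-3-en-1-yn-1-yl]-3,5,5-trimethylcyclohex-3-en-1-yl]oxy(tert-butyl)dimethylsilane
Conditions: CBr4, PPh3, CH2Cl2, −20 °C
Reagents that add atoms: tetrabromomethane BrC(Br)(Br)Br
Why: Appel bromination of a primary allylic alcohol, which at low temperature should proceed without allylic transposition or loss of alkene geometry.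

Step 19
Reactants: 25 [(1R)-4-[(3E)-5-bromo-3-methylpent-3-en-1-yn-1-yl]-3,5,5-trimethylcyclohex-3-en-1-yl]oxy(tert-butyl)dimethylsilane
Product: 26 diethyl [(2E)-5-[(4R)-4-(tert-butyldimethylsilyloxy)-2,6,6-trimethylcyclohex-1-en-1-yl]-3-methylpent-2-en-4-yn-1-yl]phosphonate
Conditions: P(OEt)3, 90 °C
Reagents that add atoms: triethyl phosphite CCOP(OCC)OCC
Why: Michaelis–Arbuzov reaction of a primary allylic bromide should give the allylic phosphonate.

Step 20
Reactants: 23 (2E)-3-methylpent-2-en-4-yn-1-ol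
Product: 27 (2E)-3-methylpent-2-en-4-ynal
Conditions: MnO2, CH2Cl2, rt; used as a solution
Reagents that add atoms: none
Why: selective allylic oxidation by MnO2, which leaves the terminal alkyne and the alkene geometry alone.

Step 21
Reactants: 27 (2E)-3-methylpent-2-en-4-ynal; 28 (triphenyl-λ5-phosphanylidene)acetaldehyde
Product: 29 (2E,4E)-5-methylhepta-2,4-dien-6-ynal
Conditions: 28 (1.05 equiv), toluene, 70 °C
Reagents that add atoms: none
Why: Wittig reaction with a stabilised ylide should add the two-carbon enal unit with E-selectivity, and the more conjugated product reacts more slowly with the ylide than the starting enal.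

Step 22
Reactants: 26 diethyl [(2E)-5-[(4R)-4-(tert-butyldimethylsilyloxy)-2,6,6-trimethylcyclohex-1-en-1-yl]-3-methylpent-2-en-4-yn-1-yl]phosphonate; 29 (2E,4E)-5-methylhepta-2,4-dien-6-ynal
Product: 30 tert-butyl-[(1R)-4-[(3E,5E,7E,9E)-3,10-dimethyldodeca-3,5,7,9-tetraene-1,11-diyn-1-yl]-3,5,5-trimethylcyclohex-3-en-1-yl]oxy-dimethylsilane
Conditions: NaN(SiMe3)2, THF, −78 °C; then 29, −78 to 0 °C
Reagents that add atoms: none
Why: Horner–Wadsworth–Emmons olefination of an allylic phosphonate anion with an enal should form the central disubstituted alkene mainly as the E-isomer, with carbonyl addition outrunning proton transfer from the terminal alkyne.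

Step 23
Reactants: 30 tert-butyl-[(1R)-4-[(3E,5E,7E,9E)-3,10-dimethyldodeca-3,5,7,9-tetraene-1,11-diyn-1-yl]-3,5,5-trimethylcyclohex-3-en-1-yl]oxy-dimethylsilane
Product: 31 (1R)-4-[(3E,5E,7E,9E)-3,10-dimethyldodeca-3,5,7,9-tetraene-1,11-diyn-1-yl]-3,5,5-trimethylcyclohex-3-en-1-ol
Conditions: Bu4NF, THF, 0 °C to rt, dark
Reagents that add atoms: none
Why: fluoride desilylation of the secondary silyl ether before the lactone exists, so that the later steps need no deprotection.

Step 24
Reactants: 32 propiolic acid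
Product: 33 (2E)-2,3-dibromoprop-2-enoic acid
Conditions: Br2, CHCl3, 0 °C to rt, dark; recrystallise
Reagents that add atoms: bromine BrBr
Why: anti addition of bromine to the alkyne should give the E-dibromide, in which the C3 bromine is cis to the carboxyl as the lactonisation requires.

Step 25
Reactants: 31 (1R)-4-[(3E,5E,7E,9E)-3,10-dimethyldodeca-3,5,7,9-tetraene-1,11-diyn-1-yl]-3,5,5-trimethylcyclohex-3-en-1-ol; 33 (2E)-2,3-dibromoprop-2-enoic acid
Product: 35 (5Z)-3-bromo-5-[(2E,4E,6E,8E)-11-[(4R)-4-hydroxy-2,6,6-trimethylcyclohex-1-en-1-yl]-2,9-dimethylundeca-2,4,6,8-tetraen-10-yn-1-ylidene]furan-2(5H)-one, via enynoic acid 34 (not isolated)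
Conditions: 33 (1.3 equiv), Pd(PPh3)4 (5 mol %), CuI (10 mol %), Et3N, MeCN, rt, degassed, dark
Reagents that add atoms: none
Why: tandem Sonogashira coupling and lactonisation, in which the C3 bromide (β to the carboxylate) couples first and the carboxylate then adds anti across the alkyne in the 5-exo-dig mode, which should fix the Z-ylidene geometry and leave the C–Br bond next to the carbonyl for the last step.

Step 26
Reactants: 35 (5Z)-3-bromo-5-[(2E,4E,6E,8E)-11-[(4R)-4-hydroxy-2,6,6-trimethylcyclohex-1-en-1-yl]-2,9-dimethylundeca-2,4,6,8-tetraen-10-yn-1-ylidene]furan-2(5H)-one; 19 (1S,2S,4R)-2,6,6-trimethyl-1-[(E)-2-(tributylstannyl)ethenyl]cyclohexane-1,2,4-triol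
Product: 36 (5Z)-5-[(2E,4E,6E,8E)-11-[(4R)-4-hydroxy-2,6,6-trimethylcyclohex-1-en-1-yl]-2,9-dimethylundeca-2,4,6,8-tetraen-10-yn-1-ylidene]-3-[(E)-2-[(1S,2S,4R)-1,2,4-trihydroxy-2,6,6-trimethylcyclohexyl]ethenyl]furan-2(5H)-one
Conditions: Pd2(dba)3 (5 mol %), AsPh3 (40 mol %), CuI (10 mol %), DMF, rt, dark
Reagents that add atoms: none
Why: Stille coupling of the α-bromo butenolide with the E-vinylstannane under neutral conditions should proceed with retention of both alkene geometries and tolerate the four free hydroxyls, so the target is reached without a final deprotection.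

**Compound list**

1 | (S)-citramalic acid | OC(=O)C[C@](C(=O)O)(C)O | starting material
2 | 2-[(4S)-2,2,4-trimethyl-5-oxo-1,3-dioxolan-4-yl]acetic acid | OC(=O)C[C@]1(C)OC(C)(C)OC1=O | intermediate
3 | (2-methylprop-1-en-1-yl)magnesium bromide (THF solution) | CC(C)=C[Mg]Br | starting material
4 | 2-[(4S)-2,2,4-trimethyl-5-oxo-1,3-dioxolan-4-yl]acetyl chloride (not isolated) | ClC(=O)C[C@]1(C)OC(C)(C)OC1=O | intermediate
5 | (5S)-2,2,5-trimethyl-5-(4-methyl-2-oxopent-3-en-1-yl)-1,3-dioxolan-4-one | CC(C)=CC(=O)C[C@]1(C)OC(C)(C)OC1=O | intermediate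
6 | (5S)-5-[(2S)-2-hydroxy-4-methylpent-3-en-1-yl]-2,2,5-trimethyl-1,3-dioxolan-4-one | CC(C)=C[C@@H](O)C[C@]1(C)OC(C)(C)OC1=O | intermediate
7 | (5S)-5-[(2S)-2-(tert-butyldimethylsilyloxy)-4-methylpent-3-en-1-yl]-2,2,5-trimethyl-1,3-dioxolan-4-one | CC(C)=C[C@@H](O[Si](C)(C)C(C)(C)C)C[C@]1(C)OC(C)(C)OC1=O | intermediate
8 | (2S,4S)-4-(tert-butyldimethylsilyloxy)-2-hydroxy-N-methoxy-N,2,6-trimethylhept-5-enamide | CON(C)C(=O)[C@@](C)(O)C[C@H](O[Si](C)(C)C(C)(C)C)C=C(C)C | intermediate
9 | (2S,4S)-4-(tert-butyldimethylsilyloxy)-N-methoxy-N,2,6-trimethyl-2-(triethylsilyloxy)hept-5-enamide | CON(C)C(=O)[C@@](C)(O[Si](CC)(CC)CC)C[C@H](O[Si](C)(C)C(C)(C)C)C=C(C)C | intermediate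
10 | chloroiodomethane | ClCI | starting material
11 | (3S,5S)-5-(tert-butyldimethylsilyloxy)-1-chloro-3,7-dimethyl-3-(triethylsilyloxy)oct-6-en-2-one | ClCC(=O)[C@@](C)(O[Si](CC)(CC)CC)C[C@H](O[Si](C)(C)C(C)(C)C)C=C(C)C | intermediate
12 | (3S,5S)-5-(tert-butyldimethylsilyloxy)-3,7-dimethyl-2-oxo-3-(triethylsilyloxy)oct-6-en-1-yl benzoate | O=C(OCC(=O)[C@@](C)(O[Si](CC)(CC)CC)C[C@H](O[Si](C)(C)C(C)(C)C)C=C(C)C)c1ccccc1 | intermediate
13 | [(1R,2S,4R)-4-(tert-butyldimethylsilyloxy)-1-hydroxy-2,6,6-trimethyl-2-(triethylsilyloxy)cyclohexyl]methyl benzoate | O=C(OC[C@]1(O)C(C)(C)C[C@@H](O[Si](C)(C)C(C)(C)C)C[C@]1(C)O[Si](CC)(CC)CC)c1ccccc1 | intermediate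
14 | (1R,2S,4R)-4-(tert-butyldimethylsilyloxy)-1-(hydroxymethyl)-2,6,6-trimethyl-2-(triethylsilyloxy)cyclohexan-1-ol | OC[C@]1(O)C(C)(C)C[C@@H](O[Si](C)(C)C(C)(C)C)C[C@]1(C)O[Si](CC)(CC)CC | intermediate
15 | (1S,2S,4R)-4-(tert-butyldimethylsilyloxy)-1-hydroxy-2,6,6-trimethyl-2-(triethylsilyloxy)cyclohexane-1-carbaldehyde | O=C[C@]1(O)C(C)(C)C[C@@H](O[Si](C)(C)C(C)(C)C)C[C@]1(C)O[Si](CC)(CC)CC | intermediate
16 | dimethyl (1-diazo-2-oxopropyl)phosphonate | CC(=O)C(=[N+]=[N-])P(=O)(OC)OC | starting material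
17 | (1R,2S,4R)-4-(tert-butyldimethylsilyloxy)-1-ethynyl-2,6,6-trimethyl-2-(triethylsilyloxy)cyclohexan-1-ol | C#C[C@]1(O)C(C)(C)C[C@@H](O[Si](C)(C)C(C)(C)C)C[C@]1(C)O[Si](CC)(CC)CC | intermediate
18 | (1R,2S,4R)-1-ethynyl-2,6,6-trimethylcyclohexane-1,2,4-triol | C#C[C@]1(O)C(C)(C)C[C@@H](O)C[C@]1(C)O | intermediate
19 | (1S,2S,4R)-2,6,6-trimethyl-1-[(E)-2-(tributylstannyl)ethenyl]cyclohexane-1,2,4-triol | CCCC[Sn](CCCC)(CCCC)/C=C/[C@]1(O)C(C)(C)C[C@@H](O)C[C@]1(C)O | intermediate
20 | (4R,6R)-4-hydroxy-2,2,6-trimethylcyclohexan-1-one (actinol) | O=C1C(C)(C)C[C@H](O)C[C@H]1C | starting material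
21 | (4R,6R)-4-(tert-butyldimethylsilyloxy)-2,2,6-trimethylcyclohexan-1-one | O=C1C(C)(C)C[C@H](O[Si](C)(C)C(C)(C)C)C[C@H]1C | intermediate
22 | (4R)-4-(tert-butyldimethylsilyloxy)-2,6,6-trimethylcyclohex-1-en-1-yl trifluoromethanesulfonate | CC1=C(OS(=O)(=O)C(F)(F)F)C(C)(C)C[C@H](O[Si](C)(C)C(C)(C)C)C1 | intermediate
23 | (2E)-3-methylpent-2-en-4-yn-1-ol | C#C/C(C)=C/CO | starting material
24 | (2E)-5-[(4R)-4-(tert-butyldimethylsilyloxy)-2,6,6-trimethylcyclohex-1-en-1-yl]-3-methylpent-2-en-4-yn-1-ol | CC1=C(C#C/C(C)=C/CO)C(C)(C)C[C@H](O[Si](C)(C)C(C)(C)C)C1 | intermediate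
25 | [(1R)-4-[(3E)-5-bromo-3-methylpent-3-en-1-yn-1-yl]-3,5,5-trimethylcyclohex-3-en-1-yl]oxy(tert-butyl)dimethylsilane | CC1=C(C#C/C(C)=C/CBr)C(C)(C)C[C@H](O[Si](C)(C)C(C)(C)C)C1 | intermediate
26 | diethyl [(2E)-5-[(4R)-4-(tert-butyldimethylsilyloxy)-2,6,6-trimethylcyclohex-1-en-1-yl]-3-methylpent-2-en-4-yn-1-yl]phosphonate | CC1=C(C#C/C(C)=C/CP(=O)(OCC)OCC)C(C)(C)C[C@H](O[Si](C)(C)C(C)(C)C)C1 | intermediate
27 | (2E)-3-methylpent-2-en-4-ynal | C#C/C(C)=C/C=O | intermediate
28 | (triphenyl-λ5-phosphanylidene)acetaldehyde | O=CC=P(c1ccccc1)(c1ccccc1)c1ccccc1 | starting material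
29 | (2E,4E)-5-methylhepta-2,4-dien-6-ynal | C#C/C(C)=C/C=C/C=O | intermediate
30 | tert-butyl-[(1R)-4-[(3E,5E,7E,9E)-3,10-dimethyldodeca-3,5,7,9-tetraene-1,11-diyn-1-yl]-3,5,5-trimethylcyclohex-3-en-1-yl]oxy-dimethylsilane | CC1=C(C#C/C(C)=C/C=C/C=C/C=C(C)/C#C)C(C)(C)C[C@H](O[Si](C)(C)C(C)(C)C)C1 | intermediate
31 | (1R)-4-[(3E,5E,7E,9E)-3,10-dimethyldodeca-3,5,7,9-tetraene-1,11-diyn-1-yl]-3,5,5-trimethylcyclohex-3-en-1-ol | CC1=C(C#C/C(C)=C/C=C/C=C/C=C(C)/C#C)C(C)(C)C[C@H](O)C1 | intermediate
32 | propiolic acid (prop-2-ynoic acid) | C#CC(=O)O | starting material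
33 | (2E)-2,3-dibromoprop-2-enoic acid | OC(=O)/C(Br)=C\Br | intermediate
34 | (2E,6E,8E,10E,12E)-2-bromo-15-[(4R)-4-hydroxy-2,6,6-trimethylcyclohex-1-en-1-yl]-6,13-dimethylpentadeca-2,6,8,10,12-pentaene-4,14-diynoic acid (not isolated) | CC1=C(C#C/C(C)=C/C=C/C=C/C=C(C)/C#C/C=C(/Br)C(=O)O)C(C)(C)C[C@H](O)C1 | intermediate
35 | (5Z)-3-bromo-5-[(2E,4E,6E,8E)-11-[(4R)-4-hydroxy-2,6,6-trimethylcyclohex-1-en-1-yl]-2,9-dimethylundeca-2,4,6,8-tetraen-10-yn-1-ylidene]furan-2(5H)-one | CC1=C(C#C/C(C)=C/C=C/C=C/C=C(C)/C=C2C=C(Br)C(=O)O/2)C(C)(C)C[C@H](O)C1 | intermediate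
36 | (5Z)-5-[(2E,4E,6E,8E)-11-[(4R)-4-hydroxy-2,6,6-trimethylcyclohex-1-en-1-yl]-2,9-dimethylundeca-2,4,6,8-tetraen-10-yn-1-ylidene]-3-[(E)-2-[(1S,2S,4R)-1,2,4-trihydroxy-2,6,6-trimethylcyclohexyl]ethenyl]furan-2(5H)-one | CC1=C(C#C/C(C)=C/C=C/C=C/C=C(C)/C=C2C=C(/C=C/[C@]3(O)C(C)(C)C[C@@H](O)C[C@]3(C)O)C(=O)O/2)C(C)(C)C[C@H](O)C1 | target

**Step count and risks**

Total step count: 26. Longest linear sequence: 15 steps (steps 1 to 14, then step 26).

Steps most likely to fail:

Step 9. The alkoxyl radical at C6 may fragment (toward the oxygen-bearing C5, or back to the C1 radical) before it is reduced; the alkene may simply be reduced without closure; or the radical may add to the wrong face of the carbonyl. The fallback sets out from 12 and comes back at 13. The alkene of 12 would be epoxidised with mCPBA to (3S,5S)-5-(tert-butyldimethylsilyloxy)-5-(3,3-dimethyloxiran-2-yl)-3-methyl-2-oxo-3-(triethylsilyloxy)pentyl benzoate F1 (both epoxide epimers serve). Cp2TiCl, a trivalent titanium reagent made from Cp2TiCl2 and Zn in THF, would then open the epoxide at its tertiary carbon (Nugent–RajanBabu opening). The same C1 radical closes onto the titanium-bound ketone, and a second equivalent of the reagent captures the alkoxyl radical at once, giving the 2-hydroxy analogue of 13, [4-(tert-butyldimethylsilyloxy)-1,5-dihydroxy-2,6,6-trimethyl-2-(triethylsilyloxy)cyclohexyl]methyl benzoate F2. Its secondary hydroxyl would be converted with PhOC(S)Cl and 4-(dimethylamino)pyridine into the phenyl thionocarbonate F3 and removed by Barton–McCombie deoxygenation (Bu3SnH, AIBN, toluene, 90 °C) to reach 13.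

Step 12. The α-hydroxy aldehyde may undergo base-triggered α-ketol ring expansion in K2CO3/MeOH, and addition to the neopentyl carbonyl may be slow. The fallback sets out from 15 and comes back at 19. Takai-type stannylolefination with divalent chromium (CrCl2, Bu3SnCHBr2, LiI, THF/DMF, rt) would convert 15 under neutral conditions directly into (1S,2S,4R)-4-(tert-butyldimethylsilyloxy)-2,6,6-trimethyl-1-[(E)-2-(tributylstannyl)ethenyl]-2-(triethylsilyloxy)cyclohexan-1-ol F4. Bu4NF in THF would then remove both silyl groups to give 19.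

Step 25. On the long polyenyne the coupling may be followed by 6-endo instead of 5-exo lactonisation; the terminal alkyne may dimerise oxidatively; a second alkyne may couple at the remaining C–Br bond; and the tetraene may degrade under palladium and copper. The fallback builds the lactone on the small enyne first; it sets out from 29 (with 33 and 26) and comes back at 35. Aldehyde 29 and acid 33 under the same Pd(PPh3)4/CuI/Et3N conditions would give, through (2E,6E,8E)-2-bromo-6-methyl-10-oxodeca-2,6,8-trien-4-ynoic acid F5, the aldehyde (2E,4E)-6-[(2Z)-4-bromo-5-oxofuran-2(5H)-ylidene]-5-methylhexa-2,4-dienal F6. Horner–Wadsworth–Emmons reaction of F6 with the anion of 26 (NaN(SiMe3)2, THF, −78 °C) would give the tert-butyldimethylsilyl ether of 35 F7. HF·pyridine in THF/pyridine would then free the ring A hydroxyl to give 35.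

Further compounds
F1 | step 9 | (3S,5S)-5-(tert-butyldimethylsilyloxy)-5-(3,3-dimethyloxiran-2-yl)-3-methyl-2-oxo-3-(triethylsilyloxy)pentyl benzoate (both epoxide epimers) | O=C(OCC(=O)[C@@](C)(O[Si](CC)(CC)CC)C[C@H](O[Si](C)(C)C(C)(C)C)C1OC1(C)C)c1ccccc1
F2 | step 9 | [4-(tert-butyldimethylsilyloxy)-1,5-dihydroxy-2,6,6-trimethyl-2-(triethylsilyloxy)cyclohexyl]methyl benzoate, ring configuration as in 13, both epimers at the new carbinol | O=C(OC[C@]1(O)C(C)(C)C(O)[C@@H](O[Si](C)(C)C(C)(C)C)C[C@]1(C)O[Si](CC)(CC)CC)c1ccccc1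
F3 | step 9 | phenyl thionocarbonate of F2 at the secondary hydroxyl | O=C(OC[C@]1(O)C(C)(C)C(OC(=S)Oc2ccccc2)[C@@H](O[Si](C)(C)C(C)(C)C)C[C@]1(C)O[Si](CC)(CC)CC)c1ccccc1
F4 | step 12 | (1S,2S,4R)-4-(tert-butyldimethylsilyloxy)-2,6,6-trimethyl-1-[(E)-2-(tributylstannyl)ethenyl]-2-(triethylsilyloxy)cyclohexan-1-ol | CCCC[Sn](CCCC)(CCCC)/C=C/[C@]1(O)C(C)(C)C[C@@H](O[Si](C)(C)C(C)(C)C)C[C@]1(C)O[Si](CC)(CC)CC
F5 | step 25 | (2E,6E,8E)-2-bromo-6-methyl-10-oxodeca-2,6,8-trien-4-ynoic acid (not isolated) | OC(=O)/C(Br)=C\C#C/C(C)=C/C=C/C=O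
F6 | step 25 | (2E,4E)-6-[(2Z)-4-bromo-5-oxofuran-2(5H)-ylidene]-5-methylhexa-2,4-dienal | O=C/C=C/C=C(C)/C=C1C=C(Br)C(=O)O/1
F7 | step 25 | tert-butyldimethylsilyl ether of 35 | CC1=C(C#C/C(C)=C/C=C/C=C/C=C(C)/C=C2C=C(Br)C(=O)O/2)C(C)(C)C[C@H](O[Si](C)(C)C(C)(C)C)C1
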